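**Assumption:** (S)- and (R)-but-3-yn-2-ol and (R)-1-bromo-3-chloro-2-methylpropane are taken as purchasable chiral building blocks. "C1–C14" in the Why lines is the target chain: C1 = CO2H, C3 and C6 = the ring carbons on oxygen, C13 = the ketone.

## Retrosynthetic overview

1. Target 22 ⇐ propenyl acid 21 + methyl vinyl ketone (cross-metathesis; the enone comes last).
2. The 1,2-dioxane is the only ring and is closed once (step 10), by the C6 hydroperoxide adding to the C3 aldehyde. The C3–CH2CO2H bond follows by axial addition of a ketene acetal to the cyclic peroxycarbenium ion. The C6–OO bond comes from hydroperoxysilylation of an ethylidene.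
3. Key step: Ireland–Claisen [3,3] rearrangement of butanoate 10. It makes C4–C5, sets C4 by chirality transfer from (R)-but-3-yn-2-ol and leaves the C6 ethylidene.
4. Allylic alcohol 9 ⇐ side-chain Grignard 8 + (R)-but-3-yn-2-ol (Cu-catalysed carbomagnesiation, C6–C7).
5. Side chain 6 ⇐ anti-SN2' ethylation of a picolinate from (S)-but-3-yn-2-ol (sets C10) + (R)-1-bromo-3-chloro-2-methylpropane (brings C8).

## Route

Step 1
Reactants: 1 (S)-but-3-yn-2-ol; 2 (R)-1-bromo-3-chloro-2-methylpropane
Product: 3 (2S,6S)-7-chloro-6-methylhept-3-yn-2-ol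
Conditions: n-BuLi (2.1 equiv), THF, −78 → 0 °C; then 2, DMPU, 0 °C → rt; H2O
Reagents that add atoms: none
Why: The alkoxide–acetylide dianion of 1 is C-alkylated at the bromide end of 2 (acetylide SN2 alkylation, Br leaving far faster than Cl), and neither bought stereocentre is touched.

Step 2
Reactants: 3 (2S,6S)-7-chloro-6-methylhept-3-yn-2-ol
Product: 4 (2S,3E,6S)-7-chloro-6-methylhept-3-en-2-ol
Conditions: NaAlH2(OCH2CH2OMe)2, THF, 0 °C → rt; aq. work-up
Reagents that add atoms: none
Why: Alkoxide-directed trans-hydroalumination of the propargylic alcohol and protonolysis give only the (E)-allylic alcohol, with the carbinol centre and the primary chloride untouched.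

Step 3
Reactants: 4 (2S,3E,6S)-7-chloro-6-methylhept-3-en-2-ol
Product: 5 (2S,3E,6S)-7-chloro-6-methylhept-3-en-2-yl pyridine-2-carboxylate
Conditions: picolinic acid, DCC, DMAP (cat.), CH2Cl2, rt
Reagents that add atoms: pyridine-2-carboxylic acid, OC(=O)c1ccccn1
Why: Steglich esterification installs the chelating picolinate leaving group without touching the carbinol configuration.

Step 4
Reactants: 5 (2S,3E,6S)-7-chloro-6-methylhept-3-en-2-yl pyridine-2-carboxylate
Product: 6 (2E,4S,6S)-7-chloro-4-ethyl-6-methylhept-2-ene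
Conditions: EtMgBr (2 equiv), CuBr·SMe2 (20 mol%), THF, −40 → 0 °C
Reagents that add atoms: ethylmagnesium bromide, CC[Mg]Br
Why: Copper-catalysed allylic substitution of the picolinate goes anti-SN2' (ethyl enters at the γ-carbon opposite the leaving group in the conformer with the carbinol H eclipsing the alkene), so the (S)-carbinol centre is traded for the (S)-ethyl centre C10 and an (E)-propenyl group.

Step 5
Reactants: 6 (2E,4S,6S)-7-chloro-4-ethyl-6-methylhept-2-ene; 7 (R)-but-3-yn-2-ol
Product: 9 (2R,5S,7S,8E)-7-ethyl-5-methyl-3-methylidenedec-8-en-2-ol, via Grignard reagent 8 (not isolated)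
Conditions: Mg, THF, reflux; add to 7 pre-treated with i-PrMgCl (1.0 equiv); CuI (10 mol%), THF–Et2O, 0 °C → rt; aq. NH4Cl
Reagents that add atoms: none
Why: Magnesium inserts into the primary C–Cl bond and the Grignard adds across the alkyne of the magnesium alkoxide of 7 in a CuI-catalysed, alkoxide-directed anti-carbomagnesiation that places the alkyl group on the internal carbon, leaving the bought carbinol centre unchanged.

Step 6
Reactants: 9 (2R,5S,7S,8E)-7-ethyl-5-methyl-3-methylidenedec-8-en-2-ol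
Product: 10 (2R,5S,7S,8E)-7-ethyl-5-methyl-3-methylidenedec-8-en-2-yl butanoate
Conditions: n-PrCOCl, pyridine, DMAP (cat.), CH2Cl2, 0 °C → rt
Reagents that add atoms: butanoyl chloride, CCCC(=O)Cl
Why: DMAP-catalysed acylation of the secondary allylic alcohol proceeds with retention because the C–O bond is not broken.

Step 7
Reactants: 10 (2R,5S,7S,8E)-7-ethyl-5-methyl-3-methylidenedec-8-en-2-yl butanoate
Product: 13 (2S,4E,6S,8S,9E)-2,8-diethyl-4-ethylidene-6-methylundec-9-en-1-ol, via silyl ketene acetal 11 (not isolated), via trimethylsilyl ester 12 (not isolated)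
Conditions: LDA (LiN(i-Pr)2), THF, −78 °C; TMSCl, −78 → 50 °C; then LiAlH4, 0 °C; aq. work-up
Reagents that add atoms: none
Why: Kinetic enolisation in THF gives the (E)-silyl ketene acetal, whose chair Ireland–Claisen [3,3]-sigmatropic rearrangement (carbinol methyl equatorial) forms C4–C5 and transfers the (R)-carbinol chirality to the (S)-ethyl centre C4 (about 9:1, set by the enolate E/Z ratio) while creating the (E)-ethylidene at C6, and LiAlH4 reduces the silyl ester in the same pot.

Step 8
Reactants: 13 (2S,4E,6S,8S,9E)-2,8-diethyl-4-ethylidene-6-methylundec-9-en-1-ol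
Product: 14 (2S,4R,6S,8S,9E)-2,4,8-triethyl-6-methyl-4-[(triethylsilyl)peroxy]undec-9-en-1-ol (4R shown; 4S epimer also formed)
Conditions: Co(thd)2 [bis(2,2,6,6-tetramethylheptane-3,5-dionato)cobalt] (10 mol%), O2 (1 atm), Et3SiH, ClCH2CH2Cl, rt
Reagents that add atoms: dioxygen, O=O; triethylsilane, CC[SiH](CC)CC
Why: In this Mukaiyama–Isayama hydroperoxysilylation the cobalt hydride delivers H to the CH end of the trisubstituted alkene only (the 1,2-disubstituted propenyl group reacts far more slowly) and the tertiary C6 radical is trapped by O2 and silylated; the flanking C4 and C8 centres give no useful facial bias, so C6 forms as a roughly 1:1 epimer pair that is carried on and separated after step 11.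

Step 9
Reactants: 14 (2S,4R,6S,8S,9E)-2,4,8-triethyl-6-methyl-4-[(triethylsilyl)peroxy]undec-9-en-1-ol
Product: 15 (2S,4R,6S,8S,9E)-2,4,8-triethyl-6-methyl-4-[(triethylsilyl)peroxy]undec-9-enal
Conditions: Dess–Martin periodinane, CH2Cl2, 0 °C → rt
Reagents that add atoms: none
Why: Dess–Martin oxidation converts the primary alcohol into the C3 aldehyde under near-neutral conditions that spare the silyl peroxide and the α-stereocentre.

Step 10
Reactants: 15 (2S,4R,6S,8S,9E)-2,4,8-triethyl-6-methyl-4-[(triethylsilyl)peroxy]undec-9-enal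
Product: 18 (4S,6R)-4,6-diethyl-6-[(2S,4S,5E)-4-ethyl-2-methylhept-5-en-1-yl]-3-methoxy-1,2-dioxane (C3 anomers), via hydroperoxy aldehyde 16 (not isolated), via cyclic peroxyhemiacetal 17 (not isolated)
Conditions: TsOH·H2O (10 mol%), MeOH, rt
Reagents that add atoms: methanol, CO
Why: Acidic methanol removes the silyl group, the freed C6 hydroperoxide closes onto the aldehyde (peroxy-hemiacetal formation, which closes the 1,2-dioxane) and acetal exchange gives the methyl peroxyacetal, whose C3 configuration does not matter because C3 is ionised in the next step.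

Step 11
Reactants: 18 (4S,6R)-4,6-diethyl-6-[(2S,4S,5E)-4-ethyl-2-methylhept-5-en-1-yl]-3-methoxy-1,2-dioxane
Product: 21 2-[(3S,4S,6R)-4,6-diethyl-6-[(2S,4S,5E)-4-ethyl-2-methylhept-5-en-1-yl]-1,2-dioxan-3-yl]acetic acid, via peroxycarbenium triflate 19 (not isolated), via trimethylsilyl ester 20 (not isolated)
Conditions: CH2=C(OSiMe3)2, TMSOTf (0.3 equiv), CH2Cl2, −78 °C; then H2O; chromatography (removes the 6S epimer)
Reagents that add atoms: ketene bis(trimethylsilyl) acetal, C=C(O[Si](C)(C)C)O[Si](C)(C)C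
Why: TMSOTf ionises the peroxyacetal to a cyclic peroxycarbenium ion that the ketene acetal captures (Mukaiyama-type addition) along the axial trajectory of the half-chair with the C4 ethyl pseudo-equatorial (the other half-chair suffers a 1,3-diaxial clash with the axial C6 substituent), which sets C3 cis to the C4 ethyl.

Step 12
Reactants: 21 2-[(3S,4S,6R)-4,6-diethyl-6-[(2S,4S,5E)-4-ethyl-2-methylhept-5-en-1-yl]-1,2-dioxan-3-yl]acetic acid
Product: 22 2-[(3S,4S,6R)-4,6-diethyl-6-[(2S,4S,5E)-4-ethyl-2-methyl-7-oxooct-5-en-1-yl]-1,2-dioxan-3-yl]acetic acid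
Conditions: methyl vinyl ketone (5 equiv), second-generation Hoveyda–Grubbs catalyst (10 mol%), CH2Cl2, 40 °C
Reagents that add atoms: methyl vinyl ketone, C=CC(C)=O
Why: Olefin cross-metathesis of the propenyl group with excess enone gives the thermodynamically favoured (E)-enone and propene, and ruthenium alkylidenes tolerate the dialkyl peroxide and the free acid.

## Compound list

1 | (S)-but-3-yn-2-ol | C[C@H](O)C#C | starting material
2 | (R)-1-bromo-3-chloro-2-methylpropane | BrC[C@H](C)CCl | starting material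
3 | (2S,6S)-7-chloro-6-methylhept-3-yn-2-ol | C[C@H](O)C#CC[C@H](C)CCl | intermediate
4 | (2S,3E,6S)-7-chloro-6-methylhept-3-en-2-ol | C[C@H](O)/C=C/C[C@H](C)CCl | intermediate
5 | (2S,3E,6S)-7-chloro-6-methylhept-3-en-2-yl pyridine-2-carboxylate | C[C@H](OC(=O)c1ccccn1)/C=C/C[C@H](C)CCl | intermediate
6 | (2E,4S,6S)-7-chloro-4-ethyl-6-methylhept-2-ene | CC[C@H](/C=C/C)C[C@H](C)CCl | intermediate
7 | (R)-but-3-yn-2-ol | C[C@@H](O)C#C | starting material
8 | [(2S,4S,5E)-4-ethyl-2-methylhept-5-en-1-yl]magnesium chloride | CC[C@H](/C=C/C)C[C@H](C)C[Mg]Cl | intermediate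
9 | (2R,5S,7S,8E)-7-ethyl-5-methyl-3-methylidenedec-8-en-2-ol | CC[C@H](/C=C/C)C[C@H](C)CC(=C)[C@@H](C)O | intermediate
10 | (2R,5S,7S,8E)-7-ethyl-5-methyl-3-methylidenedec-8-en-2-yl butanoate | CC[C@H](/C=C/C)C[C@H](C)CC(=C)[C@@H](C)OC(=O)CCC | intermediate
11 | (E)-trimethylsilyl ketene acetal of 10 (ethyl cis to the allyl oxygen) | CC[C@H](/C=C/C)C[C@H](C)CC(=C)[C@@H](C)O/C(O[Si](C)(C)C)=C\CC | intermediate
12 | trimethylsilyl (2S,4E,6S,8S,9E)-2,8-diethyl-4-ethylidene-6-methylundec-9-enoate | CC[C@H](/C=C/C)C[C@H](C)C/C(=C\C)C[C@H](CC)C(=O)O[Si](C)(C)C | intermediate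
13 | (2S,4E,6S,8S,9E)-2,8-diethyl-4-ethylidene-6-methylundec-9-en-1-ol | CC[C@H](/C=C/C)C[C@H](C)C/C(=C\C)C[C@H](CC)CO | intermediate
14 | (2S,4R,6S,8S,9E)-2,4,8-triethyl-6-methyl-4-[(triethylsilyl)peroxy]undec-9-en-1-ol (4R shown; carried together with its 4S epimer) | CC[C@H](/C=C/C)C[C@H](C)C[C@](OO[Si](CC)(CC)CC)(CC)C[C@H](CC)CO | intermediate
15 | (2S,4R,6S,8S,9E)-2,4,8-triethyl-6-methyl-4-[(triethylsilyl)peroxy]undec-9-enal (4R shown; carried together with its 4S epimer) | CC[C@H](/C=C/C)C[C@H](C)C[C@](OO[Si](CC)(CC)CC)(CC)C[C@H](CC)C=O | intermediate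
16 | (2S,4R,6S,8S,9E)-2,4,8-triethyl-4-hydroperoxy-6-methylundec-9-enal | CC[C@H](/C=C/C)C[C@H](C)C[C@](OO)(CC)C[C@H](CC)C=O | intermediate
17 | (4S,6R)-4,6-diethyl-6-[(2S,4S,5E)-4-ethyl-2-methylhept-5-en-1-yl]-1,2-dioxan-3-ol (C3 anomers) | CC[C@H](/C=C/C)C[C@H](C)C[C@]1(CC)C[C@H](CC)C(O)OO1 | intermediate
18 | (4S,6R)-4,6-diethyl-6-[(2S,4S,5E)-4-ethyl-2-methylhept-5-en-1-yl]-3-methoxy-1,2-dioxane (C3 anomers; 6R shown, carried together with its 6S epimer) | CC[C@H](/C=C/C)C[C@H](C)C[C@]1(CC)C[C@H](CC)C(OC)OO1 | intermediate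
19 | (4S,6R)-4,6-diethyl-6-[(2S,4S,5E)-4-ethyl-2-methylhept-5-en-1-yl]-5,6-dihydro-4H-1,2-dioxin-2-ium triflate (cyclic peroxycarbenium ion) | CC[C@H](/C=C/C)C[C@H](C)C[C@]1(CC)C[C@H](CC)C=[O+]O1.[O-]S(=O)(=O)C(F)(F)F | intermediate
20 | trimethylsilyl 2-[(3S,4S,6R)-4,6-diethyl-6-[(2S,4S,5E)-4-ethyl-2-methylhept-5-en-1-yl]-1,2-dioxan-3-yl]acetate | CC[C@H](/C=C/C)C[C@H](C)C[C@]1(CC)C[C@H](CC)[C@H](CC(=O)O[Si](C)(C)C)OO1 | intermediate
21 | 2-[(3S,4S,6R)-4,6-diethyl-6-[(2S,4S,5E)-4-ethyl-2-methylhept-5-en-1-yl]-1,2-dioxan-3-yl]acetic acid | CC[C@H](/C=C/C)C[C@H](C)C[C@]1(CC)C[C@H](CC)[C@H](CC(=O)O)OO1 | intermediate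
22 | 2-[(3S,4S,6R)-4,6-diethyl-6-[(2S,4S,5E)-4-ethyl-2-methyl-7-oxooct-5-en-1-yl]-1,2-dioxan-3-yl]acetic acid | CC[C@H](/C=C/C(C)=O)C[C@H](C)C[C@]1(CC)C[C@H](CC)[C@H](CC(=O)O)OO1 | target

## Step count

Total steps: 12. Longest linear sequence: 12 (from 1 and 2 to 22; 7 is bought and enters at step 5).

## Three steps most likely to fail

**Step 8 (hydroperoxysilylation; C6).** The radical capture has no facial control, so half of the material ends as the 6S epimer, and some reaction at the propenyl group is possible. The fallback sets out from alcohol 13 and makes the C6–O bond by an ionic ring closure instead of radical trapping. Dess–Martin oxidation gives the aldehyde (2S,4E,6S,8S,9E)-2,8-diethyl-4-ethylidene-6-methylundec-9-enal F1. Anhydrous H2O2 in MeOH with catalytic TsOH converts it into the methoxy hydroperoxide (2S,4E,6S,8S,9E)-2,8-diethyl-4-ethylidene-1-methoxy-6-methylundec-9-en-1-yl hydroperoxide F2. Bloodworth cycloperoxymercuration (Hg(OAc)2, catalytic HClO4, CH2Cl2) then adds the hydroperoxide 6-exo to the tertiary alkene carbon through a chair with the C4 ethyl equatorial, giving the organomercurial (4S,6R)-6-[1-(acetoxymercurio)ethyl]-4-ethyl-6-[(2S,4S,5E)-4-ethyl-2-methylhept-5-en-1-yl]-3-methoxy-1,2-dioxane F3. Reductive demercuration (NaBH4, aqueous NaOH) turns the mercurated arm into the C6 ethyl group and returns to the route at 18. The C6 ratio is then decided in a reversible ring closure and is not predictable in advance, so separation of C6 epimers may still be needed.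

**Step 11 (peroxycarbenium alkylation; C3).** The Lewis acid may also ionise the tertiary C6–O bond (fragmentation), and the bis-silyl ketene acetal has not been shown on such a substrate. The fallback sets out from aldehyde 15 and forms the C3–O bond last, by conjugate addition. Wittig olefination with Ph3P=CHCO2Me gives the enoate methyl (2E,4S,6R,8S,10S,11E)-4,6,10-triethyl-8-methyl-6-[(triethylsilyl)peroxy]trideca-2,11-dienoate F4. Fluoride (Bu4NF, THF) removes the silyl group and the peroxy anion closes 6-exo onto the enoate (intramolecular oxa-Michael addition) to give methyl 2-[(3S,4S,6R)-4,6-diethyl-6-[(2S,4S,5E)-4-ethyl-2-methylhept-5-en-1-yl]-1,2-dioxan-3-yl]acetate F5, which is separated from its C3 and C6 isomers. LiOH in aqueous THF then gives 21, where the route is rejoined. The 3,4-cis to trans ratio of this closure is uncertain and may favour the trans isomer.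

**Step 12 (cross-metathesis).** The internal alkene is branched at the allylic carbon, so metathesis may be slow or incomplete. The fallback sets out from 21 and builds the enone by cleavage and olefination. Ozonolysis (O3, CH2Cl2, −78 °C; Me2S), which dialkyl peroxides survive, gives the aldehyde 2-[(3S,4S,6R)-4,6-diethyl-6-[(2S,4S)-4-formyl-2-methylhexyl]-1,2-dioxan-3-yl]acetic acid F6. Wittig reaction with excess Ph3P=CHC(O)CH3 gives the (E)-enone 22 directly.

## Further compounds

F1 | step 8 | (2S,4E,6S,8S,9E)-2,8-diethyl-4-ethylidene-6-methylundec-9-enal | CC[C@H](/C=C/C)C[C@H](C)C/C(=C\C)C[C@H](CC)C=O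
F2 | step 8 | (2S,4E,6S,8S,9E)-2,8-diethyl-4-ethylidene-1-methoxy-6-methylundec-9-en-1-yl hydroperoxide (C1 epimers) | CC[C@H](/C=C/C)C[C@H](C)C/C(=C\C)C[C@H](CC)C(OC)OO
F3 | step 8 | (4S,6R)-6-[1-(acetoxymercurio)ethyl]-4-ethyl-6-[(2S,4S,5E)-4-ethyl-2-methylhept-5-en-1-yl]-3-methoxy-1,2-dioxane | CC[C@H](/C=C/C)C[C@H](C)C[C@]1(C(C)[Hg]OC(C)=O)C[C@H](CC)C(OC)OO1
F4 | step 11 | methyl (2E,4S,6R,8S,10S,11E)-4,6,10-triethyl-8-methyl-6-[(triethylsilyl)peroxy]trideca-2,11-dienoate | CC[C@H](/C=C/C)C[C@H](C)C[C@](OO[Si](CC)(CC)CC)(CC)C[C@H](CC)/C=C/C(=O)OC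
F5 | step 11 | methyl 2-[(3S,4S,6R)-4,6-diethyl-6-[(2S,4S,5E)-4-ethyl-2-methylhept-5-en-1-yl]-1,2-dioxan-3-yl]acetate | CC[C@H](/C=C/C)C[C@H](C)C[C@]1(CC)C[C@H](CC)[C@H](CC(=O)OC)OO1
F6 | step 12 | 2-[(3S,4S,6R)-4,6-diethyl-6-[(2S,4S)-4-formyl-2-methylhexyl]-1,2-dioxan-3-yl]acetic acid | CC[C@H](C=O)C[C@H](C)C[C@]1(CC)C[C@H](CC)[C@H](CC(=O)O)OO1
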